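Add target and substrate at each reading before trusting any rate read from them, which is how I began on these flasks.

| flask | substrate | reagent | initiator | remark | time |
|---|---|---|---|---|---|
| cedar | 0.23 M | 1.5 equiv | 2.7 mol% | run made earlier |  |
| ash | 0.68 M | 1.5 equiv | 2.7 mol% | run made earlier |  |
| south-east | 0.34 M | 3.00 equiv | 10 mol% |  | 12 min |
| north-west | 0.34 M | 1.50 equiv | 2.7 mol% |  | 4.0 min |

- cedar (time / s: target / %, substrate / %): 10.0: 2.9, 97.5; 20.0: 4.8, 95.2; 30.0: 6.1, 93.1; 50.0: 10.5, 89.3
- ash (time / s: target / %, substrate / %): 10.0: 3.6, 95.6; 15.0: 5.8, 94.4; 25.0: 9.3, 91.1; 30.0: 10.6, 88.9; 40.0: 14.3, 85.9; 50.0: 17.4, 82.6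

(standard deviation of a reading: 0.3 percentage points)

- what was read earlier has a scatter of 0.3 percentage points, one standard deviation

- the winner by amount of target, in percent of the substrate charged; "neither" if no more than 2 percentage points parts them (south-east / north-west / neither)
- how much target is there at the end, in percent of the substrate charged: south-east
- how much target is there at the end, in percent of the substrate charged: north-west

The last cedar reading gave a pseudo-first-order constant for substrate of 0.00226 s⁻¹ and the last ash reading 0.00382 s⁻¹, a concentration order of 0.484, so at 0.34 M I took 0.00273 s⁻¹ for north-west. Neither run varied the initiator, so the 0.00526 s⁻¹ I took for south-east, by the square root of the loading, was an assumption.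

But the last ash sum of 100% carried a scatter of 0.42 percentage points, and dividing that by the target-time area gave the hidden-loss ceiling, the first-order constant for loss of target that the balance could conceal at one standard deviation, 9.75 × 10⁻⁴ s⁻¹. Target gains as ks·c_substrate and loses at most as kl·c_target, and the gain leads early, but c_substrate falls as c_target climbs. The ceiling's half-life, 11.8 min, matches the south-east time.

So I put south-east between 58.0% and 97.7%. For north-west, on its own time, I put 42.4% to 48.1%, which leaves south-east ahead. The forecast chose south-east, with 96% and 46%, holding that “there is no visible loss to side products”.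

The flask gave south-east, 64.7% against north-west's 39.3%, which lies below my north-west range.

    initiator → 2 initiating radical (k = 0.00350 s⁻¹)
    substrate + initiating radical → capped initiator + first chain carrier (k = 14000 L mol⁻¹ s⁻¹)
    reagent + first chain carrier ⇌ target + second chain carrier (K = 0.150, k = 21000 L mol⁻¹ s⁻¹)
    substrate + second chain carrier → by-product + first chain carrier (k = 820 L mol⁻¹ s⁻¹)
    2 second chain carrier → ended chains (k = 3.00 × 10⁶ L mol⁻¹ s⁻¹)
    target → over-reaction product (k = 6.90 × 10⁻⁴ s⁻¹)
    2 reagent → homo dimer (k = 0.00590 L mol⁻¹ s⁻¹)

South-east ended with 29.5% over-reaction product beside 5.84% substrate. Between 6.00 min and 12.0 min its over-reaction product rose 17 points, less than the 24 points the ceiling allowed on that target. North-west, read on to 10 min, gained 12 points of over-reaction product after 4.0 min, against a ceiling of 16 points.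

The data are simulated for substances that don't exist, noise included.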